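# Proposed synthesis of CNP0211607.1 (25) by copper-catalysed borylative lactonisation

## The problem

Compound 25 is a depsidone. Ring A (the benzoyl ring with methoxy, methyl and hydroxy groups) and ring B (the fully substituted ring) are joined by a diaryl ether oxygen and an aryl ester, which close a seven-membered dioxepinone. Ring B also carries a fused five-membered 3-hydroxy lactone. The ether oxygen lies between two aryl carbons that each have two ortho substituents, so a late copper-mediated coupling of two finished rings is the least reliable bond to build on. The only stereocentre is C1, the hemiacetal carbon of the hydroxy lactone (R); nothing else is chiral, so it must be set by a reagent or catalyst. C1 is also labile, because the lactol can open to the ortho-formyl benzoic acid and re-close on either face. The free C1–OH therefore has to appear in the last operation, under conditions that do not equilibrate it. The aryl ester of the seven-membered ring is opened by alkoxide or hydroxide, and the two phenols do not tolerate strong oxidants. The enabling feature is that C1 is an aldehyde-level carbon on ring B directly ortho to the carboxyl carbon C3. In an ortho-formyl benzoate, boron can be added to the aldehyde carbon while the aldehyde oxygen closes onto the ester, so C1 is fixed as a C–B centre inside the finished lactone and exchanged for OH with retention at the end.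

## Retrosynthesis

**C1–OH from C1–B.** The C1–O(H) bond of 25 is traced back to a C1–B bond in the diphenol boronate 23. Amine-oxide oxidation passes through the O-boryl hemiacetal 24, so the lactol oxygen stays capped until the final hydrolysis. Cutting here, and not at the lactone C–O bond, avoids forming the hemiacetal under equilibrating conditions. The forward reaction must proceed with retention and without base on the free lactol.

**Phenol protection.** 23 comes from the bis(benzyl ether) 22 by hydrogenolysis. The benzyl groups are removed while C1 is still a C–B centre that cannot ring-open. Benzyl is chosen because the copper step needs no acidic OH and the removal is neutral.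

**Key disconnection.** In 22 the C1–B bond and the lactone O–C3 bond are cut together. This gives the ortho-formyl methyl ester 20 and bis(pinacolato)diboron 21. Compared with adding a hydroxyl equivalent to the aldehyde, boron gives a centre that survives deprotection. The forward step needs face selection at a di-ortho-substituted aryl aldehyde and must leave the aryl ester of the seven-membered ring intact.

**Seven-membered lactone.** 20 is the benzyl ether of phenol 19. The aryl ester C–O bond of 19 is cut to the hydroxy acid 17, which arises from the tert-butyl ester diethyl acetal 16 by one acid treatment. Closing the ester last is preferred to closing the ether last, because lactonisation onto the only phenol that can reach the acid is intramolecular and tolerant of crowding.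

**Ring B.** The two ring B C–C bonds flanking the ester-bearing carbon and the methyl-bearing carbon are cut. 16 goes back to the cyclohexane-1,3-dione 15, and 15 to the 2-aryloxy enone 12 plus dimethyl malonate 13 (through Michael adduct 14). This builds the hexasubstituted ring around the ether oxygen instead of coupling two crowded arenes. The price is an oxidation (15 to 16).

**Aryloxy enone.** The C=C bond of 12 is cut to ketone 10 and 2,2-diethoxyacetaldehyde 11. The O–CH2 bond of 10 is cut to phenol 8 and 1-bromobutan-2-one 9. The hindered aryl–O–aryl bond is thus replaced by a simple O-alkylation. The condensation must occur at the aryloxy-bearing methylene, not at the ethyl group.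

**Ring A.** 8 is the tert-butyl ester of acid 7, obtained from salicylaldehyde 6. The formyl group of 6 is placed ortho to the hydroxyl of phenol 5. Phenol 5 comes from aldehyde 3 by aryl formate 4, 3 from 2, and 2 from creosol 1. Each substituent enters at the only free position ortho to a phenol, so no isomers need separating.

## Roads not taken

**Alternative 1:** Michael–Claisen annulation as the strategic step.
- **Cut and key step:** the two ring B C–C bonds; 13 adds to an aryloxy enone, the ring closes and is dehydrogenated to diaryl ether A1.
- **Merits:** A1 is the same compound as 16, so the chemistry is sound; steps 9 and 10 of the chosen route use it. It builds the crowded ring without aryl ether coupling.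
- **Weak point:** as a full plan it ends by lactonisation and hydrolysis of the ring B ester next to the aldehyde. C1 then forms as a free lactol under equilibrating conditions, with no element to choose its face, and the result is racemate A2.
- **Comparison:** this plan is about three steps shorter and needs no boron and no second benzylation. The chosen plan spends those steps to obtain a defined C1.

**Alternative 2:** carboxyl radical relay onto the ring B methyl group.
- **Cut and key step:** the lactone CH2–O bond; K2S2O8 with CuCl2 converts the ortho-methyl benzoic acid A4 into phthalide A3 by 1,5-hydrogen transfer to a carboxyl radical and C–O bond formation at divalent copper.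
- **Merits:** ring B would come from a simple dimethyl resorcylate unit, and no aldehyde is carried. The relay is regiospecific and leaves the ring A methyl group untouched.
- **Weak points:** A3 is one oxidation level below the target, so a second oxidation at the same carbon is needed, and that hydroxylation has no stereocontrol. Persulfate radicals require the electron-rich rings to be deactivated as acetates. The two preformed rings must still be joined through the tetra-ortho-substituted ether.
- **Comparison:** it would be shorter if the ether coupling succeeded. The chosen plan avoids that coupling and sets C1, at the cost of a longer ring B construction.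

**Alternative 3:** quinol spirolactone ring expansion.
- **Cut and key step:** the ester O–aryl bond of ring B; PhI(OAc)2 (a trivalent iodine oxidant) oxidises the para-aryloxy phenol A6 so the ring A carboxylate adds at the ether-bearing carbon, giving spiro ketal-lactone A7; BF3·OEt2 then shifts the acyloxy oxygen to the neighbouring CH and the ring rearomatises to A5.
- **Merits:** A5 is the same compound as 19. The diaryl ether is made while it has only three ortho substituents, and the fourth oxygen is introduced afterwards.
- **Weak points:** the phenol to be oxidised is a hydrogen-bonded salicylate flanked by ester and aldehyde, which resists phenol oxidation. A pentasubstituted ring B aldehyde must be made separately, and a hindered aryl ether coupling is still required.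
- **Comparison:** it says nothing about C1 and would need the same borylative end game, so it is a possible substitute for steps 7 to 12, more convergent but resting on an untested oxidation. The chosen plan uses only classical condensations there.

Key step: step 14

Assumption: the lactol carbon C1 of 25 is taken to hold its configuration in the crystal and, during a short work-up, in cold, amine-free, weakly acidic solution; in basic or warm protic solution it would equilibrate through the open formyl acid.

## Route

Step 1
Reactants: 1 creosol (2-methoxy-4-methylphenol)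
Product: 2 2-hydroxy-3-methoxy-5-methylbenzaldehyde
Conditions: MgCl2, Et3N, (CH2O)n, CH3CN, reflux; aq HCl work-up
Reagents that add atoms: paraformaldehyde (formaldehyde units), C=O
Why: Magnesium phenoxide-directed ortho-formylation (Casnati–Skattebøl); only one position ortho to the hydroxyl is free, and a second formaldehyde accepts the hydride.

Step 2
Reactants: 2 2-hydroxy-3-methoxy-5-methylbenzaldehyde
Product: 3 2-(benzyloxy)-3-methoxy-5-methylbenzaldehyde
Conditions: BnBr, K2CO3, DMF, rt
Reagents that add atoms: benzyl bromide, BrCc1ccccc1
Why: Williamson ether synthesis on the phenoxide; the benzyl group blocks this oxygen for the later selective alkylation of its neighbour.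

Step 3
Reactants: 3 2-(benzyloxy)-3-methoxy-5-methylbenzaldehyde
Product: 5 2-(benzyloxy)-3-methoxy-5-methylphenol, via aryl formate 4 (not isolated)
Conditions: mCPBA, CH2Cl2, 0 °C to rt; aq NaHCO3 wash; then K2CO3 (0.2 equiv), CH3OH, rt
Reagents that add atoms: 3-chloroperbenzoic acid, OOC(=O)c1cccc(Cl)c1
Why: Baeyer–Villiger oxidation of an electron-rich ortho-alkoxy benzaldehyde, in which the aryl group migrates; the formate is then cleaved by methanolysis.

Step 4
Reactants: 5 2-(benzyloxy)-3-methoxy-5-methylphenol
Product: 6 3-(benzyloxy)-2-hydroxy-4-methoxy-6-methylbenzaldehyde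
Conditions: MgCl2, Et3N, (CH2O)n, THF, reflux; aq HCl work-up
Reagents that add atoms: paraformaldehyde (formaldehyde units), C=O
Why: Second magnesium-mediated ortho-formylation; the only free ortho position lies between the hydroxyl and the methyl group and is also para to the methoxy group.

Step 5
Reactants: 6 3-(benzyloxy)-2-hydroxy-4-methoxy-6-methylbenzaldehyde
Product: 7 3-(benzyloxy)-2-hydroxy-4-methoxy-6-methylbenzoic acid
Conditions: NaClO2, NaH2PO4, 2-methyl-2-butene (excess), t-BuOH–THF–H2O, 0 °C to rt
Reagents that add atoms: sodium chlorite, [Na+].[O-]Cl=O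
Why: Pinnick oxidation; the alkene traps HOCl, which would otherwise chlorinate the electron-rich ring, and the acid is used without heating to avoid loss of CO2.

Step 6
Reactants: 7 3-(benzyloxy)-2-hydroxy-4-methoxy-6-methylbenzoic acid
Product: 8 tert-butyl 3-(benzyloxy)-2-hydroxy-4-methoxy-6-methylbenzoate
Conditions: Cl3CC(=NH)OC(CH3)3, CH2Cl2–cyclohexane, rt
Reagents that add atoms: tert-butyl 2,2,2-trichloroacetimidate, CC(C)(C)OC(=N)C(Cl)(Cl)Cl
Why: Acid-triggered O-alkylation of the carboxylic acid by the imidate, which is insensitive to crowding at the carbonyl and leaves the hydrogen-bonded phenol free. The tert-butyl ester is inert to the alkoxide used in step 9.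

Step 7
Reactants: 8 tert-butyl 3-(benzyloxy)-2-hydroxy-4-methoxy-6-methylbenzoate; 9 1-bromobutan-2-one
Product: 10 tert-butyl 3-(benzyloxy)-4-methoxy-6-methyl-2-(2-oxobutoxy)benzoate
Conditions: Cs2CO3, DMF, rt to 40 °C
Reagents that add atoms: none
Why: SN2 alkylation of the phenoxide by an α-bromo ketone. It forms the oxygen–carbon bond that will become the crowded diaryl ether, and the bulky tert-butyl ester suppresses cyclisation onto ring A.

Step 8
Reactants: 10 tert-butyl 3-(benzyloxy)-4-methoxy-6-methyl-2-(2-oxobutoxy)benzoate; 11 2,2-diethoxyacetaldehyde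
Product: 12 tert-butyl 3-(benzyloxy)-2-{[(2Z)-1,1-diethoxy-4-oxohex-2-en-3-yl]oxy}-4-methoxy-6-methylbenzoate
Conditions: pyrrolidine (0.2 equiv), AcOH (0.2 equiv), 4 Å molecular sieves, toluene, 50 °C
Reagents that add atoms: none
Why: Amine-catalysed aldol condensation; the aryloxy-bearing methylene is the more acidic α-position (an α-aryloxy group lowers the pKa of a ketone by roughly three units), and α-oxygenated ketones react through the oxygenated enamine. The alkene geometry is lost in the next step.

Step 9
Reactants: 12 tert-butyl 3-(benzyloxy)-2-{[(2Z)-1,1-diethoxy-4-oxohex-2-en-3-yl]oxy}-4-methoxy-6-methylbenzoate; 13 dimethyl malonate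
Product: 15 tert-butyl 3-(benzyloxy)-2-{[2-(diethoxymethyl)-3-(methoxycarbonyl)-5-methyl-4,6-dioxocyclohexyl]oxy}-4-methoxy-6-methylbenzoate (diastereomers and enol forms), via Michael adduct 14 (not isolated)
Conditions: NaOCH3, CH3OH, rt to reflux; then AcOH to pH 5
Reagents that add atoms: none
Why: Michael addition of the malonate to the acetal-bearing enone carbon, then Claisen (Dieckmann-type) closure of the ethyl-side enolate onto a malonate ester, driven by the stable dione enolate. The enolate on the aryloxy side cannot cyclise, so the substitution pattern is fixed.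

Step 10
Reactants: 15 the cyclohexane-1,3-dione of step 9
Product: 16 tert-butyl 3-(benzyloxy)-2-[2-(diethoxymethyl)-4,6-dihydroxy-3-(methoxycarbonyl)-5-methylphenoxy]-4-methoxy-6-methylbenzoate
Conditions: I2 (1.2 equiv), NaOAc (3 equiv), CH3CN, rt to 50 °C; aq Na2S2O3
Reagents that add atoms: none
Why: Iodine-mediated aromatisation of a cyclohexane-1,3-dione by α-iodination and loss of HI, then enolisation to the resorcinol. The acetate buffer protects the acetal and the tert-butyl ester, and the product ring has no free position for further iodination.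

Step 11
Reactants: 16 the resorcinol diaryl ether of step 10
Product: 17 3-(benzyloxy)-2-[2-formyl-4,6-dihydroxy-3-(methoxycarbonyl)-5-methylphenoxy]-4-methoxy-6-methylbenzoic acid
Conditions: CF3CO2H–CH2Cl2–H2O (10:10:1), 0 °C to rt
Reagents that add atoms: water, O
Why: Acidolysis of the tert-butyl ester and hydrolysis of the diethyl acetal in one operation. Water is present from the start so the oxocarbenium ion is trapped before the neighbouring methyl ester can participate, and the temperature is kept low to avoid decarboxylation.

Step 12
Reactants: 17 the formyl hydroxy acid of step 11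
Product: 19 methyl 4-(benzyloxy)-6-formyl-8-hydroxy-3-methoxy-1,9-dimethyl-11-oxo-11H-dibenzo[b,e][1,4]dioxepine-7-carboxylate, via O-acylisourea 18 (not isolated)
Conditions: DCC, DMAP (0.1 equiv), CH2Cl2 (0.005 M), 0 °C to rt
Reagents that add atoms: none
Why: Carbodiimide lactonisation (Steglich type) under high dilution, the classical closure of depsidones from 2-(2-hydroxyaryloxy)benzoic acids. Only the phenol next to the ether oxygen can reach the activated acid; the other is hydrogen-bonded to its ester and too far away.

Step 13
Reactants: 19 the depsidone phenol of step 12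
Product: 20 methyl 4,8-bis(benzyloxy)-6-formyl-3-methoxy-1,9-dimethyl-11-oxo-11H-dibenzo[b,e][1,4]dioxepine-7-carboxylate
Conditions: BnBr, K2CO3, dry DMF, rt
Reagents that add atoms: benzyl bromide, BrCc1ccccc1
Why: Williamson benzylation of the remaining phenol under dry conditions, which removes the last acidic proton before the copper step. It would also re-benzylate the ring A phenol if part of that ether were lost in step 11.

Step 14
Reactants: 20 the bis(benzyl ether) formyl ester of step 13; 21 bis(pinacolato)diboron
Product: 22 (1S)-4,11-bis(benzyloxy)-10-methoxy-5,8-dimethyl-1-(4,4,5,5-tetramethyl-1,3,2-dioxaborolan-2-yl)-1H-isobenzofuro[4,5-b][1,4]benzodioxepine-3,7-dione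
Conditions: CuCl (10 mol %), (R)-DTBM-SEGPHOS (11 mol %), NaOC(CH3)3 (10 mol %), THF, 0 °C to rt; filtration through silica gel
Reagents that add atoms: none
Why: Proposed new method: the tert-butoxide of the bisphosphine-bound monovalent copper exchanges with 21 to give a copper boryl, which adds across the aldehyde C=O of 20 with boron on carbon. The resulting copper alkoxide attacks the neighbouring methyl ester (5-exo-trig acyl substitution), closes the five-membered lactone and expels methoxide; the copper methoxide then regenerates the copper boryl from 21, releasing CH3O–Bpin. The closest known reactions are the CuCl–bisphosphine-catalysed enantioselective borylation of aldehydes to α-oxygenated boronates and the ready lactonisation of ortho-(hydroxymethyl)benzoates to phthalides. C1 is set by the face of the aldehyde that the chiral copper boryl attacks, under catalyst control alone because 20 has no stereocentre; the (S)-boronate is required, and the antipodal ligand is used if the (R)-ligand selects the other face. The step needs chemoselectivity for the aldehyde over the methyl ester and the aryl ester of the seven-membered ring, which the much higher electrophilicity of the aldehyde and the absence of free alkoxide (base equimolar to CuCl, no alcohol) should secure. If the copper alkoxide is borylated on oxygen before it lactonises, the O–B bond is cleaved on silica gel and the hydroxy ester closes to the same lactone, so both paths lead to 22. The product has no hemiacetal OH and cannot ring-open, so C1 keeps its configuration.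

Step 15
Reactants: 22 the benzyl-protected boryl lactone of step 14
Product: 23 (1S)-4,11-dihydroxy-10-methoxy-5,8-dimethyl-1-(4,4,5,5-tetramethyl-1,3,2-dioxaborolan-2-yl)-1H-isobenzofuro[4,5-b][1,4]benzodioxepine-3,7-dione
Conditions: H2 (1 atm), Pd/C (10 %), EtOAc, rt
Reagents that add atoms: none
Why: Hydrogenolysis of aryl benzyl ethers on palladium under neutral conditions, which alkyl pinacol boronates, lactones and the aryl ester should tolerate. C1 remains locked as a C–B centre while the phenols are freed.

Step 16
Reactants: 23 the diphenol boryl lactone of step 15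
Product: 25 (1R)-1,4,11-trihydroxy-10-methoxy-5,8-dimethyl-1H-isobenzofuro[4,5-b][1,4]benzodioxepine-3,7-dione (CNP0211607.1), via borate ester 24 (not isolated)
Conditions: anhydrous (CH3)3NO, CH2Cl2, 0 °C to rt; evaporation at 0 °C; pH 4 citrate buffer–EtOAc, 0 °C; immediate crystallisation
Reagents that add atoms: trimethylamine N-oxide, C[N+](C)(C)[O-]
Why: Amine-oxide oxidation of a boronic ester: the N-oxide oxygen binds boron, C1 migrates from boron to oxygen with retention and trimethylamine leaves, so (S)-C–B becomes (R)-C–O with the same spatial arrangement. The amine is removed before the O–B bond of 24 is hydrolysed in cold, weakly acidic buffer, so the free lactol never meets base, and 25 is crystallised at once.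

## Compound list

1 | creosol (2-methoxy-4-methylphenol) | COc1cc(C)ccc1O | starting material
2 | 2-hydroxy-3-methoxy-5-methylbenzaldehyde | COc1cc(C)cc(C=O)c1O | intermediate
3 | 2-(benzyloxy)-3-methoxy-5-methylbenzaldehyde | COc1cc(C)cc(C=O)c1OCc1ccccc1 | intermediate
4 | 2-(benzyloxy)-3-methoxy-5-methylphenyl formate | COc1cc(C)cc(OC=O)c1OCc1ccccc1 | intermediate (not isolated)
5 | 2-(benzyloxy)-3-methoxy-5-methylphenol | COc1cc(C)cc(O)c1OCc1ccccc1 | intermediate
6 | 3-(benzyloxy)-2-hydroxy-4-methoxy-6-methylbenzaldehyde | COc1cc(C)c(C=O)c(O)c1OCc1ccccc1 | intermediate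
7 | 3-(benzyloxy)-2-hydroxy-4-methoxy-6-methylbenzoic acid | COc1cc(C)c(C(=O)O)c(O)c1OCc1ccccc1 | intermediate
8 | tert-butyl 3-(benzyloxy)-2-hydroxy-4-methoxy-6-methylbenzoate | COc1cc(C)c(C(=O)OC(C)(C)C)c(O)c1OCc1ccccc1 | intermediate
9 | 1-bromobutan-2-one | CCC(=O)CBr | starting material
10 | tert-butyl 3-(benzyloxy)-4-methoxy-6-methyl-2-(2-oxobutoxy)benzoate | CCC(=O)COc1c(OCc2ccccc2)c(OC)cc(C)c1C(=O)OC(C)(C)C | intermediate
11 | 2,2-diethoxyacetaldehyde | CCOC(OCC)C=O | starting material
12 | tert-butyl 3-(benzyloxy)-2-{[(2Z)-1,1-diethoxy-4-oxohex-2-en-3-yl]oxy}-4-methoxy-6-methylbenzoate | CCC(=O)/C(Oc1c(OCc2ccccc2)c(OC)cc(C)c1C(=O)OC(C)(C)C)=C/C(OCC)OCC | intermediate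
13 | dimethyl malonate | COC(=O)CC(=O)OC | starting material
14 | dimethyl 2-{3-[2-(benzyloxy)-6-(tert-butoxycarbonyl)-3-methoxy-5-methylphenoxy]-1,1-diethoxy-4-oxohexan-2-yl}propanedioate (diastereomers) | CCC(=O)C(Oc1c(OCc2ccccc2)c(OC)cc(C)c1C(=O)OC(C)(C)C)C(C(OCC)OCC)C(C(=O)OC)C(=O)OC | intermediate (not isolated)
15 | tert-butyl 3-(benzyloxy)-2-{[2-(diethoxymethyl)-3-(methoxycarbonyl)-5-methyl-4,6-dioxocyclohexyl]oxy}-4-methoxy-6-methylbenzoate (diastereomers and enol forms) | COC(=O)C1C(C(OCC)OCC)C(Oc2c(OCc3ccccc3)c(OC)cc(C)c2C(=O)OC(C)(C)C)C(=O)C(C)C1=O | intermediate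
16 | tert-butyl 3-(benzyloxy)-2-[2-(diethoxymethyl)-4,6-dihydroxy-3-(methoxycarbonyl)-5-methylphenoxy]-4-methoxy-6-methylbenzoate | COc1cc(C)c(C(=O)OC(C)(C)C)c(Oc2c(O)c(C)c(O)c(C(=O)OC)c2C(OCC)OCC)c1OCc1ccccc1 | intermediate
17 | 3-(benzyloxy)-2-[2-formyl-4,6-dihydroxy-3-(methoxycarbonyl)-5-methylphenoxy]-4-methoxy-6-methylbenzoic acid | COc1cc(C)c(C(=O)O)c(Oc2c(O)c(C)c(O)c(C(=O)OC)c2C=O)c1OCc1ccccc1 | intermediate
18 | N,N'-dicyclohexyl-O-acylisourea of acid 17 | COc1cc(C)c(C(=O)OC(=NC2CCCCC2)NC2CCCCC2)c(Oc2c(O)c(C)c(O)c(C(=O)OC)c2C=O)c1OCc1ccccc1 | intermediate (not isolated)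
19 | methyl 4-(benzyloxy)-6-formyl-8-hydroxy-3-methoxy-1,9-dimethyl-11-oxo-11H-dibenzo[b,e][1,4]dioxepine-7-carboxylate | COc1cc(C)c2c(c1OCc1ccccc1)Oc1c(c(C)c(O)c(C(=O)OC)c1C=O)OC2=O | intermediate
20 | methyl 4,8-bis(benzyloxy)-6-formyl-3-methoxy-1,9-dimethyl-11-oxo-11H-dibenzo[b,e][1,4]dioxepine-7-carboxylate | COc1cc(C)c2c(c1OCc1ccccc1)Oc1c(c(C)c(OCc3ccccc3)c(C(=O)OC)c1C=O)OC2=O | intermediate
21 | bis(pinacolato)diboron | CC1(C)OB(OC1(C)C)B1OC(C)(C)C(C)(C)O1 | starting material
22 | (1S)-4,11-bis(benzyloxy)-10-methoxy-5,8-dimethyl-1-(4,4,5,5-tetramethyl-1,3,2-dioxaborolan-2-yl)-1H-isobenzofuro[4,5-b][1,4]benzodioxepine-3,7-dione | COc1cc(C)c2c(c1OCc1ccccc1)Oc1c(c(C)c(OCc3ccccc3)c3c1[C@H](B4OC(C)(C)C(C)(C)O4)OC3=O)OC2=O | intermediate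
23 | (1S)-4,11-dihydroxy-10-methoxy-5,8-dimethyl-1-(4,4,5,5-tetramethyl-1,3,2-dioxaborolan-2-yl)-1H-isobenzofuro[4,5-b][1,4]benzodioxepine-3,7-dione | COc1cc(C)c2c(c1O)Oc1c(c(C)c(O)c3c1[C@H](B4OC(C)(C)C(C)(C)O4)OC3=O)OC2=O | intermediate
24 | (1R)-4,11-dihydroxy-10-methoxy-5,8-dimethyl-1-[(4,4,5,5-tetramethyl-1,3,2-dioxaborolan-2-yl)oxy]-1H-isobenzofuro[4,5-b][1,4]benzodioxepine-3,7-dione | COc1cc(C)c2c(c1O)Oc1c(c(C)c(O)c3c1[C@H](OB4OC(C)(C)C(C)(C)O4)OC3=O)OC2=O | intermediate (not isolated)
25 | (1R)-1,4,11-trihydroxy-10-methoxy-5,8-dimethyl-1H-isobenzofuro[4,5-b][1,4]benzodioxepine-3,7-dione (CNP0211607.1) | COc1cc(C)c2c(c1O)Oc1c(c(C)c(O)c3c1[C@H](O)OC3=O)OC2=O | target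

## Step count and least certain steps

Total steps: 16. Longest linear sequence: 16 steps (1 to 25); compounds 9, 11, 13 and 21 are bought.

**Step 14 (key step).**
- *Risk:* the catalyst may turn over poorly because the copper alkoxide is slow to close onto a di-ortho-substituted ester. Face selection at a di-ortho-substituted aryl aldehyde may also be weak, since the known enantioselective borylations concern less crowded aldehydes. Trace alkoxide could open the aryl ester of the seven-membered ring.
- *Fallback (known chemistry):* starting from 20, an achiral carbene complex, chloro(1,3-dicyclohexylimidazol-2-ylidene)copper, with NaOC(CH3)3, 21 and CH3OH (2 equiv) in toluene at rt should give the racemic α-hydroxy boronate F1. Pyridinium 4-toluenesulfonate in CH2Cl2 closes it to the racemic boryl lactone F2. Preparative chromatography of F2 on a chiral stationary phase (amylose tris(3,5-dimethylphenylcarbamate)) gives the (S)-enantiomer, which is 22, and the route continues with step 15. This works because F2 has no OH and does not racemise.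

**Step 16.**
- *Risk:* erosion of configuration at C1 by ring opening while the free lactol is released, promoted by trimethylamine or by the basic N-oxide acting on the phenols; or slow oxidation of the crowded α-acyloxy boronate.
- *Fallback:* starting from 23, KHF2 in CH3OH–H2O converts the pinacol ester into the potassium trifluoroborate F3. KHSO5 (as the triple salt 2KHSO5·KHSO4·K2SO4) in acetone–water at 0 °C oxidises F3 within minutes, with retention, in an amine-free and weakly acidic medium. This gives 25 directly, which is crystallised as before.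

**Step 15.**
- *Risk:* cleavage of the benzylic C–B bond on palladium (protodeboronation) competing with removal of the hindered ring B benzyl ether.
- *Fallback:* the order of the last steps is changed. Starting from 22, anhydrous (CH3)3NO in CH2Cl2 oxidises the C–B bond first to the dibenzyl O-boryl hemiacetal F4, in which the lactol oxygen stays capped by boron. Hydrogenolysis of F4 (H2, Pd/C, dry EtOAc) then gives 24, the intermediate of step 16, which is hydrolysed and crystallised as described there.

**Step 8.**
- *Risk:* condensation at the ethyl side of the ketone, or reversible addition of pyrrolidine to the product enone holding up conversion.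
- *Fallback:* a regiochemically unambiguous route to the same dione through an ester.
  - Starting from 8, methyl bromoacetate and K2CO3 in DMF give aryloxyacetate F5.
  - Its lithium enolate (lithium diisopropylamide, THF, −78 °C) adds to 11 to give β-hydroxy ester F6.
  - Methanesulfonyl chloride and Et3N, then DBU, give the 2-aryloxy acrylate F8 through mesylate F7.
  - Methyl 3-oxopentanoate and NaOCH3 in refluxing CH3OH add to F8 and close the ring through Michael adduct F9. This gives 15, so the route continues with step 10 and steps 8 and 9 are both replaced.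

**Step 10.**
- *Risk:* iodination at the methyl-bearing carbon between the two carbonyls, from which no HI can be lost, so the reaction stalls or the ring is cleaved; slow iodination of ring A is a lesser concern.
- *Fallback:* a halogen-free dehydrogenation. Starting from 15, Pd(O2CCF3)2 (10 mol %) with DMSO (20 mol %) under O2 (1 atm) in EtOAc at 60 °C forms an enolate of divalent palladium at the ester-bearing carbon. β-Hydride elimination and enolisation give 16, and O2 re-oxidises the zerovalent palladium. No new compound is involved.

## Further compounds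

F1 | step 14 | methyl 4,8-bis(benzyloxy)-6-[hydroxy(4,4,5,5-tetramethyl-1,3,2-dioxaborolan-2-yl)methyl]-3-methoxy-1,9-dimethyl-11-oxo-11H-dibenzo[b,e][1,4]dioxepine-7-carboxylate (racemic) | COc1cc(C)c2c(c1OCc1ccccc1)Oc1c(c(C)c(OCc3ccccc3)c(C(=O)OC)c1C(O)B1OC(C)(C)C(C)(C)O1)OC2=O
F2 | step 14 | racemic 4,11-bis(benzyloxy)-10-methoxy-5,8-dimethyl-1-(4,4,5,5-tetramethyl-1,3,2-dioxaborolan-2-yl)-1H-isobenzofuro[4,5-b][1,4]benzodioxepine-3,7-dione | COc1cc(C)c2c(c1OCc1ccccc1)Oc1c(c(C)c(OCc3ccccc3)c3c1C(B4OC(C)(C)C(C)(C)O4)OC3=O)OC2=O
F3 | step 16 | potassium [(1S)-4,11-dihydroxy-10-methoxy-5,8-dimethyl-3,7-dioxo-1H-isobenzofuro[4,5-b][1,4]benzodioxepin-1-yl]trifluoroborate | [K+].COc1cc(C)c2c(c1O)Oc1c(c(C)c(O)c3c1[C@H]([B-](F)(F)F)OC3=O)OC2=O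
F4 | step 15 | (1R)-4,11-bis(benzyloxy)-10-methoxy-5,8-dimethyl-1-[(4,4,5,5-tetramethyl-1,3,2-dioxaborolan-2-yl)oxy]-1H-isobenzofuro[4,5-b][1,4]benzodioxepine-3,7-dione | COc1cc(C)c2c(c1OCc1ccccc1)Oc1c(c(C)c(OCc3ccccc3)c3c1[C@H](OB4OC(C)(C)C(C)(C)O4)OC3=O)OC2=O
F5 | step 8 | tert-butyl 3-(benzyloxy)-4-methoxy-2-(2-methoxy-2-oxoethoxy)-6-methylbenzoate | COC(=O)COc1c(OCc2ccccc2)c(OC)cc(C)c1C(=O)OC(C)(C)C
F6 | step 8 | tert-butyl 3-(benzyloxy)-2-[(4,4-diethoxy-3-hydroxy-1-methoxy-1-oxobutan-2-yl)oxy]-4-methoxy-6-methylbenzoate (diastereomers) | COC(=O)C(Oc1c(OCc2ccccc2)c(OC)cc(C)c1C(=O)OC(C)(C)C)C(O)C(OCC)OCC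
F7 | step 8 | tert-butyl 3-(benzyloxy)-2-{[4,4-diethoxy-1-methoxy-3-(methylsulfonyloxy)-1-oxobutan-2-yl]oxy}-4-methoxy-6-methylbenzoate (diastereomers) | COC(=O)C(Oc1c(OCc2ccccc2)c(OC)cc(C)c1C(=O)OC(C)(C)C)C(OS(C)(=O)=O)C(OCC)OCC
F8 | step 8 | tert-butyl 3-(benzyloxy)-2-[(4,4-diethoxy-1-methoxy-1-oxobut-2-en-2-yl)oxy]-4-methoxy-6-methylbenzoate (alkene isomers) | COC(=O)C(Oc1c(OCc2ccccc2)c(OC)cc(C)c1C(=O)OC(C)(C)C)=CC(OCC)OCC
F9 | step 8 | dimethyl 2-[2-(benzyloxy)-6-(tert-butoxycarbonyl)-3-methoxy-5-methylphenoxy]-3-(diethoxymethyl)-4-propanoylpentanedioate (diastereomers) | CCC(=O)C(C(=O)OC)C(C(OCC)OCC)C(Oc1c(OCc2ccccc2)c(OC)cc(C)c1C(=O)OC(C)(C)C)C(=O)OC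
F0 | step 10 | none | none
A1 | alternative 1 | tert-butyl 3-(benzyloxy)-2-[2-(diethoxymethyl)-4,6-dihydroxy-3-(methoxycarbonyl)-5-methylphenoxy]-4-methoxy-6-methylbenzoate (identical with 16) | COc1cc(C)c(C(=O)OC(C)(C)C)c(Oc2c(O)c(C)c(O)c(C(=O)OC)c2C(OCC)OCC)c1OCc1ccccc1
A2 | alternative 1 | racemic 1,4,11-trihydroxy-10-methoxy-5,8-dimethyl-1H-isobenzofuro[4,5-b][1,4]benzodioxepine-3,7-dione | COc1cc(C)c2c(c1O)Oc1c(c(C)c(O)c3c1C(O)OC3=O)OC2=O
A3 | alternative 2 | 4,11-diacetoxy-10-methoxy-5,8-dimethyl-1H-isobenzofuro[4,5-b][1,4]benzodioxepine-3,7-dione | COc1cc(C)c2c(c1OC(C)=O)Oc1c(c(C)c(OC(C)=O)c3c1COC3=O)OC2=O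
A4 | alternative 2 | 4,8-diacetoxy-3-methoxy-1,6,9-trimethyl-11-oxo-11H-dibenzo[b,e][1,4]dioxepine-7-carboxylic acid | COc1cc(C)c2c(c1OC(C)=O)Oc1c(c(C)c(OC(C)=O)c(C(=O)O)c1C)OC2=O
A5 | alternative 3 | methyl 4-(benzyloxy)-6-formyl-8-hydroxy-3-methoxy-1,9-dimethyl-11-oxo-11H-dibenzo[b,e][1,4]dioxepine-7-carboxylate (identical with 19) | COc1cc(C)c2c(c1OCc1ccccc1)Oc1c(c(C)c(O)c(C(=O)OC)c1C=O)OC2=O
A6 | alternative 3 | 3-(benzyloxy)-2-[2-formyl-4-hydroxy-3-(methoxycarbonyl)-5-methylphenoxy]-4-methoxy-6-methylbenzoic acid | COc1cc(C)c(C(=O)O)c(Oc2cc(C)c(O)c(C(=O)OC)c2C=O)c1OCc1ccccc1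
A7 | alternative 3 | spiro ketal-lactone: ring A 4H-1,3-benzodioxin-4-one whose C2 is the spiro carbon of a 3-formyl-4-(methoxycarbonyl)-6-methylcyclohexa-2,5-dien-1-one (carbonyl para to the spiro carbon) | COc1cc(C)c2c(c1OCc1ccccc1)OC1(OC2=O)C=C(C)C(=O)C(C(=O)OC)=C1C=O
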